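## Retrosynthetic overview

1. Target 28 ⇐ TEMPO oxidation of epoxy alcohol 27 ⇐ Sharpless epoxidation of allylic alcohol 26 ⇐ SeO2 oxidation of the isopropenyl group of 25; the 9β-OH comes from late reduction of a C9 ketone that is carried as a thioketal.
2. cis-α-Methylene-γ-lactone ⇐ C8 cyclohexanone 11: C7 enolate alkylation with bromoacetate, L-Selectride reduction/lactonisation, Eschenmoser methylenation.
3. Key step: cyclohexanone 11 ⇐ cyclopentanone 9 by a one-carbon semipinacol ring expansion (Cu(I)-triggered 1,2-shift of the quaternary C10), which inserts C9 as a masked ketone between C8 and C10.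
4. Cyclopentanone 9 (C5/C6/C10 triad) ⇐ enone 4 + isopropenyl Grignard + vinyl bromide (one-pot conjugate addition/enolate vinylation, new) ⇐ (S)-4-hydroxycyclopentenone 1.
5. Ring order: cyclopentane (purchased) → cyclohexane (ring expansion) → γ-lactone → oxirane.

Assumption: (S)-4-hydroxycyclopent-2-en-1-one is taken as commercially available (both enantiomers are sold).

Conventions: C1–C15 are elemanolide locants. The ring is C5–C10; C10 carries the C14 methyl and the C1=C2 vinyl; C5 carries C4 (with C3 and C15); C7 carries C11 (with C12 and C13). β is the face of the C10 methyl. From 9 on, every compound has 10β-methyl/10α-vinyl and a β side chain at C5 (5α-H); from 14 on the C7 side chain is β (7α-H). Building blocks that deliver two or more skeletal carbons are numbered as starting materials; one-carbon and heteroatom reagents stand under "Reagents that add atoms".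

## Route

Step 1
Reactants: 1 (S)-4-hydroxycyclopent-2-en-1-one
Product: 2 (S)-4-(tert-butyldimethylsilyloxy)cyclopent-2-en-1-one
Conditions: TBSCl, imidazole, DMF, 0 → 25 °C
Reagents that add atoms: tert-butyldimethylsilyl chloride, CC(C)(C)[Si](C)(C)Cl
Why: Imidazole-promoted silylation of the secondary alcohol; the (S) centre (future C6) is not involved.

Step 2
Reactants: 2 (S)-4-(tert-butyldimethylsilyloxy)cyclopent-2-en-1-one
Product: 3 (S)-4-(tert-butyldimethylsilyloxy)-2-iodocyclopent-2-en-1-one
Conditions: I2, pyridine, CH2Cl2, 0 → 25 °C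
Reagents that add atoms: iodine, II
Why: Johnson α-iodination of an enone (pyridine conjugate addition, iodination of the enolate, E1cB loss of pyridine) functionalises the future C10 without touching the stereocentre.

Step 3
Reactants: 3 (S)-4-(tert-butyldimethylsilyloxy)-2-iodocyclopent-2-en-1-one
Product: 4 (S)-4-(tert-butyldimethylsilyloxy)-2-methylcyclopent-2-en-1-one
Conditions: SnMe4, Pd2(dba)3 (2.5 mol%), AsPh3, CuI, NMP, 60 °C
Reagents that add atoms: tetramethyltin, C[Sn](C)(C)C
Why: Stille coupling of the α-iodoenone under neutral AsPh3/CuI conditions installs the C14 methyl without base-induced loss of the β-siloxy group.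

Step 4
Reactants: 4 (S)-4-(tert-butyldimethylsilyloxy)-2-methylcyclopent-2-en-1-one; 5 isopropenylmagnesium bromide; 6 vinyl bromide
Product: 9 (2S,3S,4S)-4-(tert-butyldimethylsilyloxy)-2-ethenyl-2-methyl-3-(prop-1-en-2-yl)cyclopentan-1-one, via magnesium enolate 7 (not isolated), via zinc enolate 8 (not isolated)
Conditions: 5 (1.3 equiv), CuBr·SMe2 (10 mol%), THF, −78 °C; ZnBr2, −78 → −20 °C; then 6, Pd(dba)2 (5 mol%), Q-Phos (10 mol%), −20 → 25 °C
Reagents that add atoms: none
Why: Proposed new method: tandem Cu-catalysed conjugate addition / Pd-catalysed α-vinylation of the derived zinc enolate with vinyl bromide, in which the cuprate adds anti to the C6 siloxy group (C5 side chain β), transmetalation to the less basic bromozinc enolate suppresses proton transfer and β-elimination of siloxide, and oxidative addition of vinyl bromide to Pd(0)/Q-Phos, transmetalation to a C-bound Pd(II) enolate on the face anti to the C5 isopropenyl group and reductive elimination set the C10 quaternary centre (vinyl α, methyl β); the closest known reactions are Noyori-type three-component enolate trapping and the Pd-catalysed α-arylation/α-vinylation of preformed zinc and lithium enolates, which have not been run in tandem with parent vinyl bromide on a tetrasubstituted β′-siloxy cyclopentanone enolate.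

Step 5
Reactants: 9 (2S,3S,4S)-4-(tert-butyldimethylsilyloxy)-2-ethenyl-2-methyl-3-(prop-1-en-2-yl)cyclopentan-1-one
Product: 10 (1S,2S,3S,4S)-4-(tert-butyldimethylsilyloxy)-2-ethenyl-2-methyl-3-(prop-1-en-2-yl)-1-[tris(methylsulfanyl)methyl]cyclopentan-1-ol (major epimer; 1-OH cis to the 2-methyl)
Conditions: HC(SMe)3, n-BuLi, THF, −78 °C; then 9, −78 → −45 °C; aq. NH4Cl
Reagents that add atoms: tris(methylthio)methane, CSC(SC)SC
Why: 1,2-Addition of the soft, weakly basic tris(methylthio)methyl carbanion (first stage of the Knapp ketone homologation) occurs anti to the pseudoaxial C10 methyl; the new C8 configuration is irrelevant because C8 becomes a carbonyl again in step 6.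

Step 6
Reactants: 10 (1S,2S,3S,4S)-4-(tert-butyldimethylsilyloxy)-2-ethenyl-2-methyl-3-(prop-1-en-2-yl)-1-[tris(methylsulfanyl)methyl]cyclopentan-1-ol
Product: 11 (3S,4S,5S)-5-(tert-butyldimethylsilyloxy)-3-ethenyl-3-methyl-2,2-bis(methylsulfanyl)-4-(prop-1-en-2-yl)cyclohexan-1-one (C8 ketone; C9 thioketal)
Conditions: Cu(MeCN)4BF4 (2.5 equiv), iPr2NEt (1.5 equiv), toluene, 75 °C
Reagents that add atoms: none
Why: Cu(I)-induced semipinacol ring expansion (Knapp synthesis of 1,2-keto thioketals): thiophilic Cu+ removes one MeS– and the bis(methylthio)carbenium ion is captured by a 1,2-shift of the electron-richer quaternary C10 (C7 is deactivated by the β-siloxy group) with retention at C10, which forms the cyclohexane, places the ketone at C8 and installs C9 as a masked carbonyl.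

Step 7
Reactants: 11 (3S,4S,5S)-5-(tert-butyldimethylsilyloxy)-3-ethenyl-3-methyl-2,2-bis(methylsulfanyl)-4-(prop-1-en-2-yl)cyclohexan-1-one; 12 methyl bromoacetate
Product: 14 methyl 6α-(tert-butyldimethylsilyloxy)-9,9-bis(methylthio)-8-oxo-13-norelema-1,3-dien-12-oate (7αH), via lithium enolate 13 (not isolated)
Conditions: LDA (1.1 equiv), THF, −78 °C; then 12, DMPU, −78 → −40 °C
Reagents that add atoms: none
Why: Enolate alkylation at the only enolisable position (C7); axial α-approach is blocked by the syn-axial C9 methylthio group, so the acetate arm enters β, trans to the 6α-siloxy group, and this equatorial centre is also the thermodynamic one.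

Step 8
Reactants: 14 methyl 6α-(tert-butyldimethylsilyloxy)-9,9-bis(methylthio)-8-oxo-13-norelema-1,3-dien-12-oate
Product: 16 6α-(tert-butyldimethylsilyloxy)-9,9-bis(methylthio)-13-norelema-1,3-dien-12,8β-olide, via hydroxy ester 15 (not isolated)
Conditions: L-Selectride, THF, −78 → 0 °C; aq. NH4Cl (non-oxidative work-up)
Reagents that add atoms: none
Why: L-Selectride reduction with equatorial hydride delivery (axial approach is blocked by the syn-axial C10 methyl) gives the axial 8β-alkoxide cis to the C7 arm, which closes the cis-fused γ-lactone by intramolecular transesterification.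

Step 9
Reactants: 16 6α-(tert-butyldimethylsilyloxy)-9,9-bis(methylthio)-13-norelema-1,3-dien-12,8β-olide
Product: 20 6α-(tert-butyldimethylsilyloxy)-9,9-bis(methylthio)elema-1,3,11(13)-trien-12,8β-olide, via lactone enolate 17 (not isolated), via Mannich base 18 (not isolated), via ammonium iodide 19 (not isolated)
Conditions: LDA, THF, −78 °C; Me2N=CH2+ I−, −78 → 0 °C; then MeI, MeOH, 25 °C; then aq. NaHCO3, CH2Cl2
Reagents that add atoms: N,N-dimethylmethyleneiminium iodide (Eschenmoser's salt), C=[N+](C)C.[I-]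
Why: Eschenmoser methylenation (Mannich reaction of the lactone enolate, N-quaternisation, base-induced Hofmann-type elimination); amine alkylation is much faster than S-alkylation of the thioketal and no stereocentre is touched.

Step 10
Reactants: 20 6α-(tert-butyldimethylsilyloxy)-9,9-bis(methylthio)elema-1,3,11(13)-trien-12,8β-olide
Product: 21 6α-hydroxy-9,9-bis(methylthio)elema-1,3,11(13)-trien-12,8β-olide
Conditions: HF·pyridine, THF/pyridine, 0 → 25 °C
Reagents that add atoms: none
Why: Fluoride-mediated Si–O cleavage under acidic buffering, which leaves the Michael-acceptor lactone and the thioketal intact.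

Step 11
Reactants: 21 6α-hydroxy-9,9-bis(methylthio)elema-1,3,11(13)-trien-12,8β-olide; 22 isobutyryl chloride
Product: 23 6α-isobutyryloxy-9,9-bis(methylthio)elema-1,3,11(13)-trien-12,8β-olide
Conditions: 22, pyridine, DMAP (cat.), CH2Cl2, 0 → 25 °C
Reagents that add atoms: none
Why: DMAP-catalysed acylation of the only free hydroxyl (C9 is still masked as the thioketal), so no site-selectivity problem arises.

Step 12
Reactants: 23 6α-isobutyryloxy-9,9-bis(methylthio)elema-1,3,11(13)-trien-12,8β-olide
Product: 24 6α-isobutyryloxy-9-oxoelema-1,3,11(13)-trien-12,8β-olide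
Conditions: PhI(OCOCF3)2 (1.5 equiv), MeCN/H2O 9:1, 0 °C
Reagents that add atoms: water, O
Why: Stork–Zhao oxidative dethioketalisation with a hypervalent iodine reagent (S-activation, hydrolysis of the thionium ion) unmasks the C9 ketone under conditions that spare the three alkenes and both esters.

Step 13
Reactants: 24 6α-isobutyryloxy-9-oxoelema-1,3,11(13)-trien-12,8β-olide
Product: 25 9β-hydroxy-6α-isobutyryloxyelema-1,3,11(13)-trien-12,8β-olide
Conditions: NaBH4, CeCl3·7H2O, MeOH, −78 °C
Reagents that add atoms: none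
Why: Luche reduction is 1,2-selective for the ketone over the α-methylene lactone, and hydride enters axially from the α face (equatorial approach is flanked by the axial C8–O and C10–CH3 bonds) to give the equatorial 9β-alcohol.

Step 14
Reactants: 25 9β-hydroxy-6α-isobutyryloxyelema-1,3,11(13)-trien-12,8β-olide
Product: 26 9β,15-dihydroxy-6α-isobutyryloxyelema-1,3,11(13)-trien-12,8β-olide
Conditions: SeO2 (0.5 equiv), t-BuOOH (2 equiv), CH2Cl2, 25 °C
Reagents that add atoms: selenium dioxide, O=[Se]=O; tert-butyl hydroperoxide, CC(C)(C)OO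
Why: Sharpless SeO2/t-BuOOH allylic oxidation (ene reaction, then [2,3]-shift of the allylseleninic acid) attacks the methyl of the only electron-rich alkene that has allylic hydrogens; the vinyl group has none and the acrylate alkene is electron-poor.

Step 15
Reactants: 26 9β,15-dihydroxy-6α-isobutyryloxyelema-1,3,11(13)-trien-12,8β-olide
Product: 27 (4S)-3,4-epoxy-9β,15-dihydroxy-6α-isobutyryloxyelema-1,11(13)-dien-12,8β-olide
Conditions: Ti(OiPr)4 (20 mol%), L-(+)-diethyl tartrate (24 mol%), t-BuOOH, 4 Å MS, CH2Cl2, −20 °C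
Reagents that add atoms: tert-butyl hydroperoxide, CC(C)(C)OO
Why: Katsuki–Sharpless asymmetric epoxidation under reagent control, L-(+)-tartrate delivering oxygen to the face that gives the (4S)-epoxy alcohol (as for (S)-2-methylglycidol); only the allylic alcohol is activated by titanium, so the vinyl and acrylate alkenes are spared.

Step 16
Reactants: 27 (4S)-3,4-epoxy-9β,15-dihydroxy-6α-isobutyryloxyelema-1,11(13)-dien-12,8β-olide
Product: 28 (4R)-3,4-epoxy-9β-hydroxy-6α-isobutyryloxy-15-oxoelema-1,11(13)-dien-12,8β-olide (target)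
Conditions: TEMPO (20 mol%), PhI(OAc)2 (1.2 equiv), CH2Cl2, 25 °C
Reagents that add atoms: none
Why: TEMPO/PhI(OAc)2 oxidation via the oxoammonium ion is selective for the primary alcohol over the hindered secondary C9–OH and leaves the epoxide untouched (the descriptor changes from 4S to 4R only through CIP priorities).

## Compound list

1 | (S)-4-hydroxycyclopent-2-en-1-one | O=C1C=C[C@@H](O)C1 | starting material
2 | (S)-4-(tert-butyldimethylsilyloxy)cyclopent-2-en-1-one | O=C1C=C[C@@H](O[Si](C)(C)C(C)(C)C)C1 | intermediate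
3 | (S)-4-(tert-butyldimethylsilyloxy)-2-iodocyclopent-2-en-1-one | O=C1C(I)=C[C@@H](O[Si](C)(C)C(C)(C)C)C1 | intermediate
4 | (S)-4-(tert-butyldimethylsilyloxy)-2-methylcyclopent-2-en-1-one | O=C1C(C)=C[C@@H](O[Si](C)(C)C(C)(C)C)C1 | intermediate
5 | isopropenylmagnesium bromide (prop-1-en-2-ylmagnesium bromide) | CC(=C)[Mg]Br | starting material
6 | vinyl bromide (bromoethene) | C=CBr | starting material
7 | magnesium enolate: bromomagnesium (3S,4S)-4-(tert-butyldimethylsilyloxy)-2-methyl-3-(prop-1-en-2-yl)cyclopent-1-en-1-olate | C=C(C)[C@@H]1[C@@H](O[Si](C)(C)C(C)(C)C)CC(O[Mg]Br)=C1C | intermediate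
8 | zinc enolate: bromozinc (3S,4S)-4-(tert-butyldimethylsilyloxy)-2-methyl-3-(prop-1-en-2-yl)cyclopent-1-en-1-olate | C=C(C)[C@@H]1[C@@H](O[Si](C)(C)C(C)(C)C)CC(O[Zn]Br)=C1C | intermediate
9 | (2S,3S,4S)-4-(tert-butyldimethylsilyloxy)-2-ethenyl-2-methyl-3-(prop-1-en-2-yl)cyclopentan-1-one (isopropenyl trans to OTBS and trans to vinyl) | C=C[C@@]1(C)[C@H](C(C)=C)[C@@H](O[Si](C)(C)C(C)(C)C)CC1=O | intermediate
10 | (1S,2S,3S,4S)-4-(tert-butyldimethylsilyloxy)-2-ethenyl-2-methyl-3-(prop-1-en-2-yl)-1-[tris(methylsulfanyl)methyl]cyclopentan-1-ol (major epimer) | C=C[C@@]1(C)[C@H](C(C)=C)[C@@H](O[Si](C)(C)C(C)(C)C)C[C@@]1(O)C(SC)(SC)SC | intermediate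
11 | (3S,4S,5S)-5-(tert-butyldimethylsilyloxy)-3-ethenyl-3-methyl-2,2-bis(methylsulfanyl)-4-(prop-1-en-2-yl)cyclohexan-1-one | C=C[C@@]1(C)[C@H](C(C)=C)[C@@H](O[Si](C)(C)C(C)(C)C)CC(=O)C1(SC)SC | intermediate
12 | methyl bromoacetate | COC(=O)CBr | starting material
13 | lithium enolate of 11 (C7=C8–OLi) | C=C[C@@]1(C)[C@H](C(C)=C)[C@@H](O[Si](C)(C)C(C)(C)C)C=C(O[Li])C1(SC)SC | intermediate
14 | methyl 6α-(tert-butyldimethylsilyloxy)-9,9-bis(methylthio)-8-oxo-13-norelema-1,3-dien-12-oate (7αH) | C=C[C@@]1(C)[C@H](C(C)=C)[C@@H](O[Si](C)(C)C(C)(C)C)[C@H](CC(=O)OC)C(=O)C1(SC)SC | intermediate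
15 | hydroxy ester: methyl 6α-(tert-butyldimethylsilyloxy)-8β-hydroxy-9,9-bis(methylthio)-13-norelema-1,3-dien-12-oate | C=C[C@@]1(C)[C@H](C(C)=C)[C@@H](O[Si](C)(C)C(C)(C)C)[C@H](CC(=O)OC)[C@H](O)C1(SC)SC | intermediate
16 | 6α-(tert-butyldimethylsilyloxy)-9,9-bis(methylthio)-13-norelema-1,3-dien-12,8β-olide (cis-fused lactone) | C=C[C@@]1(C)[C@H](C(C)=C)[C@@H](O[Si](C)(C)C(C)(C)C)[C@@H]2CC(=O)O[C@@H]2C1(SC)SC | intermediate
17 | lactone enolate: lithium enolate of 16 (C11=C12–OLi) | C=C[C@@]1(C)[C@H](C(C)=C)[C@@H](O[Si](C)(C)C(C)(C)C)[C@@H]2C=C(O[Li])O[C@@H]2C1(SC)SC | intermediate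
18 | Mannich base: 13-(dimethylamino)-6α-(tert-butyldimethylsilyloxy)-9,9-bis(methylthio)elema-1,3-dien-12,8β-olide (C11 epimers) | C=C[C@@]1(C)[C@H](C(C)=C)[C@@H](O[Si](C)(C)C(C)(C)C)[C@@H]2C(CN(C)C)C(=O)O[C@@H]2C1(SC)SC | intermediate
19 | ammonium iodide: N-methyl trimethylammonium iodide of 18 | C=C[C@@]1(C)[C@H](C(C)=C)[C@@H](O[Si](C)(C)C(C)(C)C)[C@@H]2C(C[N+](C)(C)C)C(=O)O[C@@H]2C1(SC)SC.[I-] | intermediate
20 | 6α-(tert-butyldimethylsilyloxy)-9,9-bis(methylthio)elema-1,3,11(13)-trien-12,8β-olide | C=C[C@@]1(C)[C@H](C(C)=C)[C@@H](O[Si](C)(C)C(C)(C)C)[C@@H]2C(=C)C(=O)O[C@@H]2C1(SC)SC | intermediate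
21 | 6α-hydroxy-9,9-bis(methylthio)elema-1,3,11(13)-trien-12,8β-olide | C=C[C@@]1(C)[C@H](C(C)=C)[C@@H](O)[C@@H]2C(=C)C(=O)O[C@@H]2C1(SC)SC | intermediate
22 | isobutyryl chloride (2-methylpropanoyl chloride) | CC(C)C(=O)Cl | starting material
23 | 6α-isobutyryloxy-9,9-bis(methylthio)elema-1,3,11(13)-trien-12,8β-olide | C=C[C@@]1(C)[C@H](C(C)=C)[C@@H](OC(=O)C(C)C)[C@@H]2C(=C)C(=O)O[C@@H]2C1(SC)SC | intermediate
24 | 6α-isobutyryloxy-9-oxoelema-1,3,11(13)-trien-12,8β-olide | C=C[C@@]1(C)[C@H](C(C)=C)[C@@H](OC(=O)C(C)C)[C@@H]2C(=C)C(=O)O[C@@H]2C1=O | intermediate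
25 | 9β-hydroxy-6α-isobutyryloxyelema-1,3,11(13)-trien-12,8β-olide | C=C[C@@]1(C)[C@H](C(C)=C)[C@@H](OC(=O)C(C)C)[C@@H]2C(=C)C(=O)O[C@@H]2[C@@H]1O | intermediate
26 | 9β,15-dihydroxy-6α-isobutyryloxyelema-1,3,11(13)-trien-12,8β-olide | C=C[C@@]1(C)[C@H](C(=C)CO)[C@@H](OC(=O)C(C)C)[C@@H]2C(=C)C(=O)O[C@@H]2[C@@H]1O | intermediate
27 | (4S)-3,4-epoxy-9β,15-dihydroxy-6α-isobutyryloxyelema-1,11(13)-dien-12,8β-olide | C=C[C@@]1(C)[C@H]([C@]2(CO)CO2)[C@@H](OC(=O)C(C)C)[C@@H]2C(=C)C(=O)O[C@@H]2[C@@H]1O | intermediate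
28 | (3aS,4S,5S,6S,7R,7aS)-6-ethenyl-5-[(2R)-2-formyloxiran-2-yl]-7-hydroxy-6-methyl-3-methylidene-2-oxooctahydro-1-benzofuran-4-yl 2-methylpropanoate | C=C[C@@]1(C)[C@H]([C@]2(C=O)CO2)[C@@H](OC(=O)C(C)C)[C@@H]2C(=C)C(=O)O[C@@H]2[C@@H]1O | target

Total step count: 16
Longest linear sequence: 16 steps (1 → 28)

## Steps most likely to fail, with fallbacks

Step 4 (the proposed new tandem vinylation). The zinc enolate may be protonated or lose siloxide before Pd turns over. The fallback uses known chemistry only, sets out from 4 and returns at 9. Cu-catalysed addition of 5 to 4 in the presence of TMSCl (THF, −78 °C) gives the trimethylsilyl enol ether F1. A Mukaiyama aldol of F1 with acetaldehyde (TiCl4, CH2Cl2, −78 °C), which attacks anti to the isopropenyl group, gives the β-hydroxy ketone F2. Dehydration of F2 with Martin sulfurane (CH2Cl2, 25 °C) can only form the vinyl group, because the methyl is the sole carbon with β-hydrogens, and gives 9.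

Step 6 (ring expansion). The bulky tris(methylthio)methyl adduct 10 may form poorly next to the quaternary centre, or the congested cation may react through other channels. The fallback sets out from 9 and returns at 11. The smaller bis(methylthio)methyllithium adds to 9 to give the carbinol F3. Cohen-type CuOTf-induced ring expansion of F3 (toluene, iPr2NEt, 60 °C), through the more reactive mono-thio carbenium ion and again with C10 migration, gives the α-(methylthio) ketone F4. Sulfenylation of F4 at its more acidic, sulfur-bearing C9 (NaH, THF, 0 °C, then S-methyl methanethiosulfonate) gives 11.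

Step 7 (C7 alkylation). Enolate 13 may react sluggishly with the bromoacetate or lose the β-siloxy group. The fallback sets out from 11 and returns at 14. Enolate 13 is trapped at −78 °C with the much more reactive methyl glyoxylate to give the aldol adduct F5. Dehydration of F5 with Burgess reagent (benzene, 50 °C) gives the alkylidene keto ester F6. Conjugate reduction of F6 with Stryker's reagent ([(Ph3P)CuH]6, benzene, 25 °C), with protonation to the equatorial C7 epimer, gives 14.

## Further compounds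

F1 | step 4 | trimethylsilyl enol ether: (3S,4S)-4-(tert-butyldimethylsilyloxy)-2-methyl-3-(prop-1-en-2-yl)-1-(trimethylsilyloxy)cyclopent-1-ene | C=C(C)[C@@H]1[C@@H](O[Si](C)(C)C(C)(C)C)CC(O[Si](C)(C)C)=C1C
F2 | step 4 | β-hydroxy ketone: 4-(tert-butyldimethylsilyloxy)-2-(1-hydroxyethyl)-2-methyl-3-(prop-1-en-2-yl)cyclopentan-1-one (ring centres as in 9; carbinol epimers) | CC(O)[C@@]1(C)[C@H](C(C)=C)[C@@H](O[Si](C)(C)C(C)(C)C)CC1=O
F3 | step 6 | carbinol: (1S,2S,3S,4S)-1-[bis(methylsulfanyl)methyl]-4-(tert-butyldimethylsilyloxy)-2-ethenyl-2-methyl-3-(prop-1-en-2-yl)cyclopentan-1-ol | C=C[C@@]1(C)[C@H](C(C)=C)[C@@H](O[Si](C)(C)C(C)(C)C)C[C@@]1(O)C(SC)SC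
F4 | step 6 | α-(methylthio) ketone: 6α-(tert-butyldimethylsilyloxy)-9-(methylthio)-11,12,13-trinorelema-1,3-dien-8-one (C9 epimers) | C=C[C@@]1(C)[C@H](C(C)=C)[C@@H](O[Si](C)(C)C(C)(C)C)CC(=O)C1SC
F5 | step 7 | aldol adduct: methyl 6α-(tert-butyldimethylsilyloxy)-11-hydroxy-9,9-bis(methylthio)-8-oxo-13-norelema-1,3-dien-12-oate (C11 epimers) | C=C[C@@]1(C)[C@H](C(C)=C)[C@@H](O[Si](C)(C)C(C)(C)C)[C@H](C(O)C(=O)OC)C(=O)C1(SC)SC
F6 | step 7 | alkylidene keto ester: methyl 6α-(tert-butyldimethylsilyloxy)-9,9-bis(methylthio)-8-oxo-13-norelema-1,3,7(11)-trien-12-oate | C=C[C@@]1(C)[C@H](C(C)=C)[C@@H](O[Si](C)(C)C(C)(C)C)C(=CC(=O)OC)C(=O)C1(SC)SC
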